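(Readings and results come from a simulation for substances that don't exist; the scatter is artificial.)

Whatever X you charge, G stands still at the same fraction of D, provided G is made by D meeting X and lost by G meeting X, for then X multiplies gain and loss alike and drops out.

| flask | D | X | remark | time |
|---|---|---|---|---|
| larch | 0.050 M | 1.2 equiv | run made earlier |  |
| maple | 0.050 M | 1.7 equiv | run made earlier |  |
| elm | 0.050 M | 2.6 equiv | run made earlier |  |
| alder | 0.025 M | 1.2 equiv | run made earlier |  |
| Tuesday's | 0.050 M | 1.20 equiv | everything together at the start | 2.0 h |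
| Monday's | 0.050 M | 1.20 equiv (fed, over 1.5 h) | all else is in the flask from the start; the feed brings no volume worth counting | 2.0 h |
| Thursday's | 0.050 M (fed, over 1.5 h) | 1.20 equiv | all else is in the flask from the start; the feed brings no volume worth counting | 2.0 h |

| run | time / min | G / % | D / % |
|---|---|---|---|
| larch | 15.0 | 16.7 | 24.0 |
| larch | 30.0 | 12.4 | 11.2 |
| larch | 50.0 | 8.0 | 6.1 |
| larch | 60.0 | 7.3 | 4.3 |
| larch | 80.0 | 4.8 | 3.3 |
| larch | 90.0 | 3.8 | 2.3 |
| larch | 120 | 2.8 | 1.5 |
| maple | 6.00 | 17.7 | 44.3 |
| maple | 8.00 | 18.6 | 35.8 |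
| maple | 12.0 | 18.0 | 24.6 |
| maple | 20.0 | 14.8 | 14.0 |
| maple | 30.0 | 10.3 | 7.5 |
| maple | 50.0 | 5.2 | 3.3 |
| maple | 80.0 | 2.1 | 1.5 |
| elm | 6.00 | 19.9 | 35.7 |
| elm | 8.00 | 20.3 | 27.7 |
| elm | 12.0 | 16.5 | 17.8 |
| elm | 20.0 | 10.5 | 8.7 |
| elm | 30.0 | 5.4 | 3.1 |
| elm | 50.0 | 1.4 | 1.6 |
| elm | 80.0 | 0 | 0.3 |
| alder | 6.00 | 10.1 | 65.4 |
| alder | 20.0 | 16.0 | 32.7 |
| alder | 30.0 | 16.3 | 22.4 |
| alder | 50.0 | 12.9 | 12.5 |
| alder | 80.0 | 9.3 | 6.8 |

(standard deviation of a reading: 0.3 percentage points)

- the analysis behind the earlier runs scatters by 0.3 percentage points, standard deviation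

* which flask leads in amount of G, in percent of the D charged ("all alike" within 1.5 percentage points) (Tuesday's / Monday's / Thursday's / all alike)
* how much G is there at the end, in percent of the D charged: Tuesday's
* how much G is there at the end, in percent of the D charged: Monday's
* how much G is there at the end, in percent of the D charged: Thursday's

Maple's highest G, at 8.00 min, gives G over D = 0.520. This is the crest ratio, G over D at the moment G stops rising (a selectivity factor between G's making and G's loss). It is a reading, and the true crest falls between samples. Below this ratio G rises; above it G falls.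

Maple's G halves in 19.9 min, less than the feed's 1.5 h, so in Thursday's flask I expect G to follow the crest ratio times D. I need D there. Alder, at half larch's charge, raises the reciprocal of D's fraction at half larch's pace, but alder's X is halved along with its D, so that pace fits D meeting D and D meeting X alike. I therefore reckon both ways, with larch's loss as the yardstick: Thursday's D should settle where loss equals feed.

feed pace = 0.0111 min⁻¹ of the charge

larch's loss = 0.00853 min⁻¹ of the charge, around D = 17.6%

held D, loss going with D's square = 17.6% × sqrt(feed pace / larch's loss) = 20.1%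

held D, loss going with D at larch's X = 17.6% × feed pace / larch's loss = 22.9%

G = crest ratio × held D = 10.4% to 11.9%

So my reckoning puts Thursday's G between 10.4% and 11.9%, and G should sink once the feed stops.

The forecast differs: it named Thursday's, with 2.7% for Tuesday's, 2.6% for Monday's and 15% (12% to 19%) for Thursday's: “Hand-stepping gives about 15%.”

The flasks give 2.55% for Tuesday's, 1.10% for Monday's and 9.04% for Thursday's, so Thursday's leads, but 6 percentage points below the forecast.

    X + G → E + Q (k = 0.0248 L mol⁻¹ s⁻¹)
    2 D → L (k = 0.0151 L mol⁻¹ s⁻¹)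
    D ⇌ J (K = 1.90, k = 1.18 × 10⁻⁴ s⁻¹)
    X + Z → E + Q (k = 4.69 × 10⁻⁴ L mol⁻¹ s⁻¹)
    D + X → Z + Q (k = 0.00198 L mol⁻¹ s⁻¹)
    D + X → G + Q (k = 0.0140 L mol⁻¹ s⁻¹)

In Thursday's flask, D stood at 22.1% when the feed ended at 1.50 h; the crest ratio makes that 11.5% of G, and the flask held 10.7%. Then, with the feed over, D fell to 8.55% and G to 9.04%, while E stood at 39.3%.

Take Monday's recipe charged at 0.013 M of D, which ends with D at 9.69%: the crest ratio puts the standstill at G = 5.04%. The computed G is 7.88%, more than that, so the rule reads this flask's G as past its crest and falling.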